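**Retrosynthetic overview**
1. Side chain last: target ⇐ cross-metathesis with methyl methacrylate and acetylation ⇐ reagent-controlled allylboration of the 4-formyl dihydropyran acetate 19 (sets C12).
2. Epoxide ⇐ catalyst-controlled epoxidation of the (Z)-C7=C8 alkene; dihydropyran ⇐ a 2-substituted malondialdehyde closing on the C1 aldehyde (C3 and C12 are equivalent at that stage), then lactol acetylation.
3. Key step, chosen over the usual Z-selective ring-closing metathesis or macro-alkylation onto a preformed pyran: nine-membered ring ⇐ Claisen ring expansion of the 2-methylidene-7-vinyloxepane 12, which fixes the Z-alkene (hence the cis-epoxide) and erases a deliberately racemic quaternary centre.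
4. 12 ⇐ Petasis methylenation ⇐ Baeyer–Villiger lactone 11 ⇐ trans-2,3-disubstituted cyclohexanone 10 ⇐ asymmetric malonate Michael addition to rac-6-ethenyl-6-methylcyclohex-2-enone 4 (sets C4a; C11a follows by 1,2-induction).
5. Ring order: six-membered carbocycle (bought) → oxepanone → nine-membered carbocycle → dihydropyran → epoxide.

Assumption: only the substrates and their products are numbered and every other atom source is given as a reagent with SMILES; ring compounds use the numbering C1, O2, C3, C4, C4a, C5–C11, C11a (side chain C12–C17); TBS = tert-butyldimethylsilyl, TBSO = tert-butyldimethylsilyloxy.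

**Route**

Step 1
Reactants: 1 cyclohex-2-en-1-one
Product: 2 6-(hydroxymethylidene)cyclohex-2-en-1-one
Conditions: LiN(i-Pr)2, THF, −78 °C; CF3CH2OCHO, −78 → 0 °C; aq. HCl
Reagents that add atoms: 2,2,2-trifluoroethyl formate, O=COCC(F)(F)F
Why: kinetic deprotonation of the enone at C6 and Claisen-type C-formylation with the activated formate give the chelated enol of the β-keto aldehyde; no stereocentre is formed.

Step 2
Reactants: 2 6-(hydroxymethylidene)cyclohex-2-en-1-one
Product: 3 rac-1-methyl-2-oxocyclohex-3-ene-1-carbaldehyde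
Conditions: MeI, K2CO3, acetone, rt
Reagents that add atoms: iodomethane, CI
Why: C-alkylation of the β-dicarbonyl enolate builds the quaternary carbon, left racemic on purpose because step 11 turns it into an sp2 carbon.

Step 3
Reactants: 3 rac-1-methyl-2-oxocyclohex-3-ene-1-carbaldehyde
Product: 4 rac-6-ethenyl-6-methylcyclohex-2-en-1-one
Conditions: Ph3PCH3Br, KN(SiMe3)2, THF, 0 °C; then 3, −78 → 0 °C
Reagents that add atoms: methyltriphenylphosphonium bromide (as its ylide), C[P+](c1ccccc1)(c1ccccc1)c1ccccc1.[Br-]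
Why: Wittig methylenation, in which the aldehyde reacts far faster than the hindered conjugated ketone.

Step 4
Reactants: 4 rac-6-ethenyl-6-methylcyclohex-2-en-1-one
Product: 5 dimethyl 2-[(1S)-4-ethenyl-4-methyl-3-oxocyclohexyl]propanedioate (both C4 epimers)
Conditions: CH2(CO2Me)2 (1.5 equiv), LiAl[(S)-BINOLate]2 (10 mol%), KOt-Bu (9 mol%), 4 Å MS, THF, rt
Reagents that add atoms: dimethyl malonate, COC(=O)CC(=O)OC
Why: catalytic asymmetric Michael addition with LiAl[(S)-BINOLate]2 (the (R)-catalyst gives the (R)-adduct of cyclohexenone), which should add malonate to the same face of C3 in both enantiomers of 4, setting the future C4a while the remote quaternary centre stays an epimer pair that converges in step 11.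

Step 5
Reactants: 5 dimethyl 2-[(1S)-4-ethenyl-4-methyl-3-oxocyclohexyl]propanedioate
Product: 6 2-[(1S)-4-ethenyl-3-hydroxy-4-methylcyclohexyl]propane-1,3-diol (diastereomer mixture at C3 and C4)
Conditions: LiAlH4, THF, 0 °C → reflux; aqueous work-up
Reagents that add atoms: none
Why: hydride reduction of both esters and the ketone; the new carbinol centre is irrelevant because step 7 reoxidises it.

Step 6
Reactants: 6 2-[(1S)-4-ethenyl-3-hydroxy-4-methylcyclohexyl]propane-1,3-diol
Product: 7 (5S)-5-[1,3-bis(TBSO)propan-2-yl]-2-ethenyl-2-methylcyclohexan-1-ol (diastereomer mixture at C1 and C2)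
Conditions: TBSCl (2.1 equiv), imidazole, CH2Cl2, 0 °C
Reagents that add atoms: tert-butyldimethylsilyl chloride, CC(C)(C)[Si](C)(C)Cl
Why: the two primary alcohols are silylated selectively over the neopentyl-type secondary alcohol.

Step 7
Reactants: 7 (5S)-5-[1,3-bis(TBSO)propan-2-yl]-2-ethenyl-2-methylcyclohexan-1-ol
Product: 8 (5S)-5-[1,3-bis(TBSO)propan-2-yl]-2-ethenyl-2-methylcyclohexan-1-one (both C2 epimers)
Conditions: Dess–Martin periodinane, pyridine, CH2Cl2, rt
Reagents that add atoms: none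
Why: Dess–Martin oxidation returns the ketone, now the only carbonyl group in the molecule.

Step 8
Reactants: 8 (5S)-5-[1,3-bis(TBSO)propan-2-yl]-2-ethenyl-2-methylcyclohexan-1-one
Product: 10 (5R,6S)-5-[1,3-bis(TBSO)propan-2-yl]-6-(dimethoxymethyl)-2-ethenyl-2-methylcyclohexan-1-one, via trimethylsilyl enol ether 9 (not isolated)
Conditions: Me3SiOTf, i-Pr2NEt, CH2Cl2, 0 °C; then HC(OMe)3, −78 → −40 °C
Reagents that add atoms: trimethyl orthoformate, COC(OC)OC; trimethylsilyl triflate (silyl group present in 9 only), C[Si](C)(C)OS(=O)(=O)C(F)(F)F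
Why: the ketone can enolise only toward C6 (C2 is quaternary), and Mukaiyama-type addition of the silyl enol ether to the dimethoxycarbenium ion occurs anti to the C5 substituent, giving the 5,6-trans ketone (also the thermodynamic epimer) and so setting the future C11a with C1 already at the aldehyde oxidation level.

Step 9
Reactants: 10 (5R,6S)-5-[1,3-bis(TBSO)propan-2-yl]-6-(dimethoxymethyl)-2-ethenyl-2-methylcyclohexan-1-one
Product: 11 (3S,4R)-4-[1,3-bis(TBSO)propan-2-yl]-3-(dimethoxymethyl)-7-ethenyl-7-methyloxepan-2-one (both C7 epimers)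
Conditions: 3-chloroperbenzoic acid (mCPBA), NaHCO3, CH2Cl2, 0 °C → rt
Reagents that add atoms: 3-chloroperbenzoic acid, OOC(=O)c1cccc(Cl)c1
Why: Baeyer–Villiger oxidation, in which the tertiary vinyl-bearing carbon migrates in preference to the secondary carbon carrying the electron-withdrawing acetal, while the hindered monosubstituted alkene is epoxidised much more slowly.

Step 10
Reactants: 11 (3S,4R)-4-[1,3-bis(TBSO)propan-2-yl]-3-(dimethoxymethyl)-7-ethenyl-7-methyloxepan-2-one
Product: 12 (3R,4R)-4-[1,3-bis(TBSO)propan-2-yl]-3-(dimethoxymethyl)-7-ethenyl-7-methyl-2-methylideneoxepane (both C7 epimers)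
Conditions: Cp2TiMe2 (3 equiv), toluene, 75 °C, dark; filtration through basic Al2O3
Reagents that add atoms: dimethyltitanocene, C[Ti](C)(C1C=CC=C1)C1C=CC=C1
Why: Petasis methylenation of the lactone carbonyl by Cp2Ti=CH2 formed on heating; the reagent is non-basic and no other carbonyl group is present.

Step 11
Reactants: 12 (3R,4R)-4-[1,3-bis(TBSO)propan-2-yl]-3-(dimethoxymethyl)-7-ethenyl-7-methyl-2-methylideneoxepane
Product: 13 (4Z,8R,9S)-8-[1,3-bis(TBSO)propan-2-yl]-9-(dimethoxymethyl)-5-methylcyclonon-4-en-1-one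
Conditions: toluene (0.01 M, degassed), base-washed sealed tube, 170 °C
Reagents that add atoms: none
Why: Claisen ([3,3]-sigmatropic) ring expansion of the allyl vinyl ether embedded in the oxepane: the four-carbon tether holds the ring C–C bond at the carbinol carbon pseudo-axial in the transition state, so the (Z)-trisubstituted alkene forms, both quaternary epimers converge on one ketone, and C4a and C11a are untouched.

Step 12
Reactants: 13 (4Z,8R,9S)-8-[1,3-bis(TBSO)propan-2-yl]-9-(dimethoxymethyl)-5-methylcyclonon-4-en-1-one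
Product: 14 (1Z,6R,7R)-7-[1,3-bis(TBSO)propan-2-yl]-6-(dimethoxymethyl)-1-methyl-5-methylidenecyclonon-1-ene
Conditions: Cp2TiMe2 (3 equiv), toluene, 75 °C, dark
Reagents that add atoms: dimethyltitanocene, C[Ti](C)(C1C=CC=C1)C1C=CC=C1
Why: Petasis methylenation of the hindered ketone; being non-basic it neither epimerises C11a nor eliminates methanol from the β-keto acetal, as a Wittig ylide could.

Step 13
Reactants: 14 (1Z,6R,7R)-7-[1,3-bis(TBSO)propan-2-yl]-6-(dimethoxymethyl)-1-methyl-5-methylidenecyclonon-1-ene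
Product: 15 2-[(1R,4Z,9R)-9-(dimethoxymethyl)-4-methyl-8-methylidenecyclonon-4-en-1-yl]propane-1,3-diol
Conditions: Bu4NF, THF, 0 °C → rt
Reagents that add atoms: none
Why: fluoride-mediated desilylation; acetal and alkenes are inert.

Step 14
Reactants: 15 2-[(1R,4Z,9R)-9-(dimethoxymethyl)-4-methyl-8-methylidenecyclonon-4-en-1-yl]propane-1,3-diol
Product: 17 (4aS,7Z,11aR)-1-hydroxy-7-methyl-11-methylidene-1,4a,5,6,9,10,11,11a-octahydrocyclonona[c]pyran-4-carbaldehyde, via malondialdehyde 16 (not isolated)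
Conditions: Dess–Martin periodinane (2.3 equiv), pyridine, CH2Cl2, 0 °C; aq. Na2S2O3/NaHCO3 wash; crude in THF, 1 M aq. HCl, 0 °C → rt
Reagents that add atoms: water, O
Why: Dess–Martin oxidation of the 1,3-diol gives the enolised malondialdehyde (no hydroxy aldehyde can lactolise because C1 is still an acetal), and acetal hydrolysis then frees the C1 aldehyde, which the enol oxygen captures as a six-membered cyclic hemiacetal; the two formyl groups are equivalent, so either closure gives the same dihydropyran (C1 anomer mixture).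

Step 15
Reactants: 17 (4aS,7Z,11aR)-1-hydroxy-7-methyl-11-methylidene-1,4a,5,6,9,10,11,11a-octahydrocyclonona[c]pyran-4-carbaldehyde
Product: 18 (1R,4aS,7Z,11aR)-4-formyl-7-methyl-11-methylidene-1,4a,5,6,9,10,11,11a-octahydrocyclonona[c]pyran-1-yl acetate
Conditions: Ac2O, Et3N, 4-(dimethylamino)pyridine (cat.), CH2Cl2, −20 → 0 °C
Reagents that add atoms: acetic anhydride, CC(=O)OC(C)=O
Why: O-acylation of the equilibrating lactol, which reacts in its cyclic form; the acetate is expected pseudo-axial and trans to the C11 ring carbon (anomeric effect, least hindered), which sets C1 as R.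

Step 16
Reactants: 18 (1R,4aS,7Z,11aR)-4-formyl-7-methyl-11-methylidene-1,4a,5,6,9,10,11,11a-octahydrocyclonona[c]pyran-1-yl acetate
Product: 19 (1R,4aS,7S,8R,11aR)-7,8-epoxy-4-formyl-7-methyl-11-methylidene-1,4a,5,6,7,8,9,10,11,11a-decahydrocyclonona[c]pyran-1-yl acetate
Conditions: 1,2:4,5-di-O-isopropylidene-β-D-erythro-2,3-hexodiulo-2,6-pyranose (Shi ketone, 3 equiv), KHSO5 (as 2KHSO5·KHSO4·K2SO4), NaHCO3, Bu4NHSO4 (cat.), MeCN/aq. disodium ethylenediaminetetraacetate, 0 °C
Reagents that add atoms: potassium peroxymonosulfate, [K+].[O-]S(=O)(=O)OO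
Why: Shi asymmetric epoxidation by the chiral dioxirane: the trisubstituted alkene reacts before the 1,1-disubstituted alkene and the formyl-deactivated enol ether, syn oxygen transfer keeps C6 and C9 cis, and the spiro transition state of the D-fructose-derived ketone should select the face giving (7S,8R), by analogy with its (R,R)-selective epoxidation of 1-phenylcyclohexene; hydrogencarbonate buffering spares the C1 acetate.

Step 17
Reactants: 19 (1R,4aS,7S,8R,11aR)-7,8-epoxy-4-formyl-7-methyl-11-methylidene-1,4a,5,6,7,8,9,10,11,11a-decahydrocyclonona[c]pyran-1-yl acetate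
Product: 20 (1R,4aS,7S,8R,11aR)-7,8-epoxy-4-[(1S)-1-hydroxybut-3-en-1-yl]-7-methyl-11-methylidene-1,4a,5,6,7,8,9,10,11,11a-decahydrocyclonona[c]pyran-1-yl acetate
Conditions: (−)-Ipc2B(allyl) (from (+)-α-pinene, 1 M in pentane), Et2O, −78 °C; then pH 7 buffer, MeOH, 30% H2O2, 0 °C → rt
Reagents that add atoms: (−)-B-allyldiisopinocampheylborane, C=CCB([C@H]1[C@H](C)[C@H]2C[C@@H](C1)C2(C)C)[C@H]1[C@H](C)[C@H]2C[C@@H](C1)C2(C)C
Why: Brown allylboration through a closed chair transition state; this reagent attacks the Si face of the aldehyde (as it does with benzaldehyde) and sets C12 as S under reagent control, and at −78 °C it touches neither the epoxide nor the esters.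

Step 18
Reactants: 20 (1R,4aS,7S,8R,11aR)-7,8-epoxy-4-[(1S)-1-hydroxybut-3-en-1-yl]-7-methyl-11-methylidene-1,4a,5,6,7,8,9,10,11,11a-decahydrocyclonona[c]pyran-1-yl acetate
Product: 21 (1R,4aS,7S,8R,11aR)-4-[(1S)-1-acetoxybut-3-en-1-yl]-7,8-epoxy-7-methyl-11-methylidene-1,4a,5,6,7,8,9,10,11,11a-decahydrocyclonona[c]pyran-1-yl acetate
Conditions: Ac2O, pyridine, 4-(dimethylamino)pyridine (cat.), CH2Cl2, 0 °C
Reagents that add atoms: acetic anhydride, CC(=O)OC(C)=O
Why: base-mediated acetylation of the secondary alcohol with retention at C12; no acid is present to ionise the allylic position next to the enol ether.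

Step 19
Reactants: 21 (1R,4aS,7S,8R,11aR)-4-[(1S)-1-acetoxybut-3-en-1-yl]-7,8-epoxy-7-methyl-11-methylidene-1,4a,5,6,7,8,9,10,11,11a-decahydrocyclonona[c]pyran-1-yl acetate
Product: 22 methyl (2E,5S)-5-acetoxy-5-[(1R,4aS,7S,8R,11aR)-1-acetoxy-7,8-epoxy-7-methyl-11-methylidene-1,4a,5,6,7,8,9,10,11,11a-decahydrocyclonona[c]pyran-4-yl]-2-methylpent-2-enoate (CNP0184381.3)
Conditions: methyl methacrylate (20 equiv), second-generation Hoveyda–Grubbs catalyst RuCl2(H2IMes)(=CH-C6H4-2-O-i-Pr) (10 mol%), CH2Cl2, 40 °C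
Reagents that add atoms: methyl methacrylate, C=C(C)C(=O)OC
Why: olefin cross-metathesis: the monosubstituted alkene is the only one that initiates readily, the hindered 1,1-disubstituted alkene and the trisubstituted enol ether are poor substrates, excess methacrylate gives the thermodynamically favoured (E)-trisubstituted enoate, and no stereocentre (C4a and C12 included) is touched.

**Compound list**
1 | cyclohex-2-en-1-one | O=C1C=CCCC1 | starting material
2 | 6-(hydroxymethylidene)cyclohex-2-en-1-one (enol of the 6-formyl ketone) | O=C1C=CCCC1=CO | intermediate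
3 | rac-1-methyl-2-oxocyclohex-3-ene-1-carbaldehyde | O=CC1(C)CCC=CC1=O | intermediate
4 | rac-6-ethenyl-6-methylcyclohex-2-en-1-one | C=CC1(C)CCC=CC1=O | intermediate
5 | dimethyl 2-[(1S)-4-ethenyl-4-methyl-3-oxocyclohexyl]propanedioate (both C4 epimers) | O=C1C(C)(C=C)CC[C@H](C(C(=O)OC)C(=O)OC)C1 | intermediate
6 | 2-[(1S)-4-ethenyl-3-hydroxy-4-methylcyclohexyl]propane-1,3-diol (mixture at C3 and C4) | OC1C(C)(C=C)CC[C@H](C(CO)CO)C1 | intermediate
7 | (5S)-5-[1,3-bis(TBSO)propan-2-yl]-2-ethenyl-2-methylcyclohexan-1-ol (mixture at C1 and C2) | OC1C(C)(C=C)CC[C@H](C(CO[Si](C)(C)C(C)(C)C)CO[Si](C)(C)C(C)(C)C)C1 | intermediate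
8 | (5S)-5-[1,3-bis(TBSO)propan-2-yl]-2-ethenyl-2-methylcyclohexan-1-one (both C2 epimers) | O=C1C(C)(C=C)CC[C@H](C(CO[Si](C)(C)C(C)(C)C)CO[Si](C)(C)C(C)(C)C)C1 | intermediate
9 | (3R)-3-[1,3-bis(TBSO)propan-2-yl]-6-ethenyl-6-methyl-1-(trimethylsilyloxy)cyclohex-1-ene (both C6 epimers; not isolated) | C[Si](C)(C)OC1=C[C@@H](C(CO[Si](C)(C)C(C)(C)C)CO[Si](C)(C)C(C)(C)C)CCC1(C)C=C | intermediate
10 | (5R,6S)-5-[1,3-bis(TBSO)propan-2-yl]-6-(dimethoxymethyl)-2-ethenyl-2-methylcyclohexan-1-one (5,6-trans; both C2 epimers) | O=C1C(C)(C=C)CC[C@H](C(CO[Si](C)(C)C(C)(C)C)CO[Si](C)(C)C(C)(C)C)[C@H]1C(OC)OC | intermediate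
11 | (3S,4R)-4-[1,3-bis(TBSO)propan-2-yl]-3-(dimethoxymethyl)-7-ethenyl-7-methyloxepan-2-one (both C7 epimers) | O=C1OC(C)(C=C)CC[C@H](C(CO[Si](C)(C)C(C)(C)C)CO[Si](C)(C)C(C)(C)C)[C@H]1C(OC)OC | intermediate
12 | (3R,4R)-4-[1,3-bis(TBSO)propan-2-yl]-3-(dimethoxymethyl)-7-ethenyl-7-methyl-2-methylideneoxepane (both C7 epimers) | C=C1OC(C)(C=C)CC[C@H](C(CO[Si](C)(C)C(C)(C)C)CO[Si](C)(C)C(C)(C)C)[C@H]1C(OC)OC | intermediate
13 | (4Z,8R,9S)-8-[1,3-bis(TBSO)propan-2-yl]-9-(dimethoxymethyl)-5-methylcyclonon-4-en-1-one | O=C1CC/C=C(C)\CC[C@H](C(CO[Si](C)(C)C(C)(C)C)CO[Si](C)(C)C(C)(C)C)[C@H]1C(OC)OC | intermediate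
14 | (1Z,6R,7R)-7-[1,3-bis(TBSO)propan-2-yl]-6-(dimethoxymethyl)-1-methyl-5-methylidenecyclonon-1-ene | C=C1CC/C=C(C)\CC[C@H](C(CO[Si](C)(C)C(C)(C)C)CO[Si](C)(C)C(C)(C)C)[C@H]1C(OC)OC | intermediate
15 | 2-[(1R,4Z,9R)-9-(dimethoxymethyl)-4-methyl-8-methylidenecyclonon-4-en-1-yl]propane-1,3-diol | C=C1CC/C=C(C)\CC[C@H](C(CO)CO)[C@H]1C(OC)OC | intermediate
16 | 2-[(1S,4Z,9R)-9-(dimethoxymethyl)-4-methyl-8-methylidenecyclonon-4-en-1-yl]propanedial (enolised; not isolated) | C=C1CC/C=C(C)\CC[C@H](C(C=O)C=O)[C@H]1C(OC)OC | intermediate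
17 | (4aS,7Z,11aR)-1-hydroxy-7-methyl-11-methylidene-1,4a,5,6,9,10,11,11a-octahydrocyclonona[c]pyran-4-carbaldehyde (C1 anomer mixture) | C=C1CC/C=C(C)\CC[C@@H]2C(C=O)=COC(O)[C@@H]12 | intermediate
18 | (1R,4aS,7Z,11aR)-4-formyl-7-methyl-11-methylidene-1,4a,5,6,9,10,11,11a-octahydrocyclonona[c]pyran-1-yl acetate | C=C1CC/C=C(C)\CC[C@@H]2C(C=O)=CO[C@H](OC(C)=O)[C@@H]12 | intermediate
19 | (1R,4aS,7S,8R,11aR)-7,8-epoxy-4-formyl-7-methyl-11-methylidene-1,4a,5,6,7,8,9,10,11,11a-decahydrocyclonona[c]pyran-1-yl acetate | C=C1CC[C@H]2O[C@@]2(C)CC[C@@H]2C(C=O)=CO[C@H](OC(C)=O)[C@@H]12 | intermediate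
20 | (1R,4aS,7S,8R,11aR)-7,8-epoxy-4-[(1S)-1-hydroxybut-3-en-1-yl]-7-methyl-11-methylidene-1,4a,5,6,7,8,9,10,11,11a-decahydrocyclonona[c]pyran-1-yl acetate | C=C1CC[C@H]2O[C@@]2(C)CC[C@@H]2C([C@H](CC=C)O)=CO[C@H](OC(C)=O)[C@@H]12 | intermediate
21 | (1R,4aS,7S,8R,11aR)-4-[(1S)-1-acetoxybut-3-en-1-yl]-7,8-epoxy-7-methyl-11-methylidene-1,4a,5,6,7,8,9,10,11,11a-decahydrocyclonona[c]pyran-1-yl acetate | C=C1CC[C@H]2O[C@@]2(C)CC[C@@H]2C([C@H](CC=C)OC(C)=O)=CO[C@H](OC(C)=O)[C@@H]12 | intermediate
22 | methyl (2E,5S)-5-acetoxy-5-[(1R,4aS,7S,8R,11aR)-1-acetoxy-7,8-epoxy-7-methyl-11-methylidene-1,4a,5,6,7,8,9,10,11,11a-decahydrocyclonona[c]pyran-4-yl]-2-methylpent-2-enoate | C=C1CC[C@H]2O[C@@]2(C)CC[C@@H]2C([C@H](C/C=C(\C)C(=O)OC)OC(C)=O)=CO[C@H](OC(C)=O)[C@@H]12 | target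

**Step count and risks**

Total steps: 19. Longest linear sequence: 19 (fully linear from cyclohex-2-en-1-one).

The three steps most likely to fail:

Step 11 (Claisen ring expansion). The seven-to-nine-membered version on this substituted substrate may need temperatures at which the enol ether decomposes or undergoes a [1,3] shift. The fallback sets out from enol ether 12 and replaces the thermal concerted shift by an Al(i-Bu)3-promoted, ion-pair ring expansion. Al(i-Bu)3 (3 equiv) in CH2Cl2 at −78 → −20 °C ionises the allylic C–O bond, the ion pair recombines at the vinyl terminus, and the reagent reduces the ketone as it forms. This gives the alcohol (4Z,8R,9R)-8-[1,3-bis(TBSO)propan-2-yl]-9-(dimethoxymethyl)-5-methylcyclonon-4-en-1-ol F1 (both carbinol epimers). Dess–Martin oxidation of F1 comes back to the route at ketone 13.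

Step 16 (epoxidation). The facial preference of the nine-membered ring may override the ketone catalyst and give the other cis-epoxide, and the C1 acetate is base-labile. The fallback sets out from 18 and uses the halohydrin route, which places oxygen on the face opposite to the one an electrophile attacks. NBS in THF–H2O at 0 °C gives the anti bromohydrin (1R,4aS,7S,8S,11aR)-8-bromo-4-formyl-7-hydroxy-7-methyl-11-methylidene-1,4a,5,6,7,8,9,10,11,11a-decahydrocyclonona[c]pyran-1-yl acetate F2. Ag2O in THF then closes the oxirane with inversion at C8, coming back to the route at 19.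

Step 19 (cross-metathesis). Ring closure onto the exocyclic methylene or arrest of the propagating carbene at the enol ether could compete. The fallback sets out from aldehyde 19 and builds the whole side chain in one C–C bond formation by a vinylogous Mukaiyama aldol reaction. The reagents are tert-butyl[(1-methoxy-2-methylbuta-1,3-dien-1-yl)oxy]dimethylsilane, the B-phenyl oxazaborolidinone from N-tosyl-D-tryptophan and PhBCl2 (1 equiv; the enantiomer assumed to direct Si-face attack), i-PrOH, EtCN, −78 °C. γ-Attack gives methyl (2E,5S)-5-[(1R,4aS,7S,8R,11aR)-1-acetoxy-7,8-epoxy-7-methyl-11-methylidene-1,4a,5,6,7,8,9,10,11,11a-decahydrocyclonona[c]pyran-4-yl]-5-hydroxy-2-methylpent-2-enoate F3. Acetylation of F3 (Ac2O, pyridine, 4-(dimethylamino)pyridine) comes back to the route at target 22.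

Further compounds
F1 | step 11 | (4Z,8R,9R)-8-[1,3-bis(TBSO)propan-2-yl]-9-(dimethoxymethyl)-5-methylcyclonon-4-en-1-ol (both C1 epimers) | OC1CC/C=C(C)\CC[C@H](C(CO[Si](C)(C)C(C)(C)C)CO[Si](C)(C)C(C)(C)C)[C@H]1C(OC)OC
F2 | step 16 | (1R,4aS,7S,8S,11aR)-8-bromo-4-formyl-7-hydroxy-7-methyl-11-methylidene-1,4a,5,6,7,8,9,10,11,11a-decahydrocyclonona[c]pyran-1-yl acetate | C=C1CC[C@H](Br)[C@](O)(C)CC[C@@H]2C(C=O)=CO[C@H](OC(C)=O)[C@@H]12
F3 | step 19 | methyl (2E,5S)-5-[(1R,4aS,7S,8R,11aR)-1-acetoxy-7,8-epoxy-7-methyl-11-methylidene-1,4a,5,6,7,8,9,10,11,11a-decahydrocyclonona[c]pyran-4-yl]-5-hydroxy-2-methylpent-2-enoate | C=C1CC[C@H]2O[C@@]2(C)CC[C@@H]2C([C@H](C/C=C(\C)C(=O)OC)O)=CO[C@H](OC(C)=O)[C@@H]12
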